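**Retrosynthetic overview**

1. Feature: in ring C, O1–C2(aryl) is a masked aldehyde C=O and C3–C4(=O)–C4a=C8a is a masked 1,3-dioxygenated butadiene. C2 can therefore be set on a 2-aryl-2,3-dihydropyran-4-one before ring A exists.
2. Ring A is cut last: C4a–C5 by Claisen acylation and C8a–C8 by conjugate addition followed by re-oxidation. This leads back to a 2-prenyl bis(silyloxy)diene (C5–C8 with the C6 prenyl) made from methyl acetoacetate.
3. Ring C is cut at C2–C3 and O1–C8a by an enantioselective oxa-(4+2) cycloaddition of the ring B aldehyde with Danishefsky's diene.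
4. Ring B comes from 4-hydroxybenzaldehyde by ortho,ortho-diprenylation and silylation.
5. Order of rings: B (purchased) → C (step 3) → A (steps 7–9); deprotection last. No step after step 3 enolizes C3.

Key step: step 3

Assumption: (R)-BINOL is taken to leave the Re face of the titanium-bound aryl aldehyde open, which gives (R)-C2; if the opposite sense is found, (S)-BINOL is used with nothing else changed.

Abbreviations: prenyl = 3-methylbut-2-enyl; Ar = 4-(tert-butyldimethylsilyloxy)-3,5-diprenylphenyl. The phenol is carried as a silyl ether instead of an acetal, because an acetal would be attacked under the silyl triflate conditions of step 7.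

**Route**

Step 1
Reactants: 1 4-hydroxybenzaldehyde; 2 prenyl bromide
Product: 3 4-hydroxy-3,5-diprenylbenzaldehyde
Conditions: 2 (2.5 equiv), KOH (2.5 equiv), H2O, rt; cold dilute acid to pH 6; chromatography to remove mono-C-prenyl and O-prenyl material
Reagents that add atoms: none
Why: C-alkylation of a phenoxide in water, where the hydrogen-bonded oxygen is masked and the ortho carbons react; the para position is blocked by the formyl group and SN2 attack at the primary allylic carbon gives the linear prenyl group.

Step 2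
Reactants: 3 4-hydroxy-3,5-diprenylbenzaldehyde
Product: 4 4-(tert-butyldimethylsilyloxy)-3,5-diprenylbenzaldehyde
Conditions: TBSCl, imidazole, DMF, rt to 40 °C
Reagents that add atoms: tert-butyldimethylsilyl chloride, CC(C)(C)[Si](C)(C)Cl
Why: Standard silylation of an acidic phenol; the hindered aryl silyl ether should survive CF3CO2H, TMSOTf, Pd(OAc)2 and amidine base and leave under buffered fluoride.

Step 3
Reactants: 4 4-(tert-butyldimethylsilyloxy)-3,5-diprenylbenzaldehyde; 5 Danishefsky's diene
Product: 7 (2R)-2-Ar-2,3-dihydro-4H-pyran-4-one, via silyl aldol adduct 6 (not isolated)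
Conditions: (R)-BINOL (20 mol %), Ti(OiPr)4 (10 mol %), 4 Å MS, Et2O, −20 °C; then CF3CO2H, CH2Cl2, 0 °C, short
Reagents that add atoms: none
Why: The (R)-BINOL complex of tetravalent titanium activates the aldehyde of 4, the CH2 terminus of diene 5 adds to the carbonyl carbon (C2–C3) with silyl transfer to give aldol adduct 6, and CF3CO2H then makes O1 add to the methoxy-bearing enone carbon and expel methanol (O1–C8a), so the net result is an oxa-(4+2) cycloaddition. The closest known reaction type is the catalytic enantioselective hetero-Diels–Alder (Mukaiyama aldol–cyclization) reaction of aromatic aldehydes with Danishefsky's diene under BINOL–titanium catalysis. Ring C closes in the 6-endo-trig mode by oxa-conjugate addition–elimination onto the vinylogous ester. C2 is the only new stereocenter; it is set in the C2–C3 bond-forming event by the BINOL ligand, which should leave the Re face of the bound aldehyde open and so give (R), and ring closure does not break the C2–O1 bond. The step needs face selectivity and chemoselectivity but no regiocontrol, because the diene is polarized and ring B is symmetric about its C1'–C4' axis; the meta prenyl groups are remote from the carbonyl, and the absence of a free ortho-phenol should keep the prenyl alkenes from cyclizing during the short, cold acid treatment.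

Step 4
Reactants: 8 methyl acetoacetate; 2 prenyl bromide
Product: 9 methyl 2-acetyl-5-methylhex-4-enoate (racemic)
Conditions: NaH (1.0 equiv), 8 (1.3 equiv), THF, 0 °C; 2 (1.0 equiv), 0 °C to rt
Reagents that add atoms: none
Why: Acetoacetic ester alkylation (SN2 at the primary allylic bromide by the sodium enolate); the excess of 8 suppresses dialkylation.

Step 5
Reactants: 9 methyl 2-acetyl-5-methylhex-4-enoate
Product: 10 methyl 2-prenyl-3-(trimethylsilyloxy)but-2-enoate (E/Z mixture)
Conditions: TMSCl, Et3N, toluene, rt
Reagents that add atoms: chlorotrimethylsilane, C[Si](C)(C)Cl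
Why: O-silylation of the enolized β-keto ester, the usual first stage of bis(silyloxy)diene preparation.

Step 6
Reactants: 10 methyl 2-prenyl-3-(trimethylsilyloxy)but-2-enoate
Product: 11 1-methoxy-2-prenyl-1,3-bis(trimethylsilyloxy)buta-1,3-diene
Conditions: LiN(iPr)2 (commercial solution), THF, −78 °C; TMSCl, −78 °C to rt; hexane, filtration under argon; used crude
Reagents that add atoms: chlorotrimethylsilane, C[Si](C)(C)Cl
Why: γ-Deprotonation at the methyl group gives the extended ester enolate, which is silylated on oxygen; this is the standard route to 2-alkyl-1,3-bis(silyloxy)dienes.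

Step 7
Reactants: 7 (2R)-2-Ar-2,3-dihydro-4H-pyran-4-one; 11 1-methoxy-2-prenyl-1,3-bis(trimethylsilyloxy)buta-1,3-diene
Product: 12 methyl 4-[(2S,6R)-6-Ar-4-(trimethylsilyloxy)-5,6-dihydro-2H-pyran-2-yl]-2-prenyl-3-(trimethylsilyloxy)but-2-enoate (2,6-trans ring, side-chain enol ether geometry not defined)
Conditions: 11 (1.3 equiv), TMSOTf (0.2 equiv), CH2Cl2, −78 °C; Et3N quench, pentane, cold aq. NaHCO3; used crude
Reagents that add atoms: none
Why: Mukaiyama–Michael addition: O-silylation of the vinylogous ester gives a 4-silyloxy oxocarbenium ion that the terminal CH2 of the diene attacks at C8a, axially and trans to the C2 aryl group, and silyl transfer leaves a regiodefined C4–C4a silyl enol ether without any base reaching C3.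

Step 8
Reactants: 12 bis(silyl) Michael adduct
Product: 14 methyl 2-{[(2R)-2-Ar-4-oxo-3,4-dihydro-2H-pyran-6-yl]acetyl}-5-methylhex-4-enoate (epimers at the ester α-carbon), via side-chain silyl enol ether 13 (not isolated)
Conditions: Pd(OAc)2 (1.2 equiv), MeCN, rt; Celite; then 0.5 M aq. citric acid, THF, rt
Reagents that add atoms: none
Why: Saegusa–Ito oxidation: the ring silyl enol ether transmetalates to divalent palladium at C4a and β-hydride elimination can only take the C8a hydrogen, which restores the C4a=C8a enone with the four-carbon chain now on C8a; the ester-conjugated silyl enol ether is less nucleophilic and is only hydrolyzed in the acidic work-up.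

Step 9
Reactants: 14 methyl 2-{[(2R)-2-Ar-4-oxo-3,4-dihydro-2H-pyran-6-yl]acetyl}-5-methylhex-4-enoate
Product: 15 (2R)-2-Ar-5,7-dihydroxy-6-prenylchroman-4-one
Conditions: DBU (2.5 equiv), MeCN (dilute), 0 °C to rt; AcOH, pH 5 buffer
Reagents that add atoms: none
Why: Intramolecular Claisen (Dieckmann-type) condensation: DBU reversibly removes a C8 proton (α to the C7 ketone and vinylogous to the C4 ketone), the delocalized anion acylates through C4a on the ester carbon C5 in a 6-exo-trig closure, and loss of methoxide gives a triketone that tautomerizes to the phloroglucinol ring A; ring C rules out the competing aldol mode, and the base is too weak to enolize C3, so C2 is untouched.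

Step 10
Reactants: 15 (2R)-2-Ar-5,7-dihydroxy-6-prenylchroman-4-one
Product: 16 (2R)-5,7-dihydroxy-2-(4-hydroxy-3,5-diprenylphenyl)-6-prenylchroman-4-one (target)
Conditions: Bu4NF (1.2 equiv), AcOH (1.5 equiv), THF, 0 °C
Reagents that add atoms: none
Why: Fluoride cleavage of the aryl silyl ether; buffering with acetic acid keeps the medium near neutral, so neither base-induced opening of ring C nor acid-induced cyclization of the ortho-prenyl phenols should occur.

**Compound list**

1 | 4-hydroxybenzaldehyde | O=Cc1ccc(O)cc1 | starting material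
2 | prenyl bromide (1-bromo-3-methylbut-2-ene) | CC(C)=CCBr | starting material
3 | 4-hydroxy-3,5-bis(3-methylbut-2-enyl)benzaldehyde | CC(C)=CCc1cc(C=O)cc(CC=C(C)C)c1O | intermediate
4 | 4-(tert-butyldimethylsilyloxy)-3,5-bis(3-methylbut-2-enyl)benzaldehyde | CC(C)=CCc1cc(C=O)cc(CC=C(C)C)c1O[Si](C)(C)C(C)(C)C | intermediate
5 | Danishefsky's diene, (E)-1-methoxy-3-(trimethylsilyloxy)buta-1,3-diene | CO/C=C/C(=C)O[Si](C)(C)C | starting material
6 | (1E,5R)-5-[4-(tert-butyldimethylsilyloxy)-3,5-bis(3-methylbut-2-enyl)phenyl]-1-methoxy-5-(trimethylsilyloxy)pent-1-en-3-one | CO/C=C/C(=O)C[C@@H](O[Si](C)(C)C)c1cc(CC=C(C)C)c(O[Si](C)(C)C(C)(C)C)c(CC=C(C)C)c1 | intermediate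
7 | (2R)-2-[4-(tert-butyldimethylsilyloxy)-3,5-bis(3-methylbut-2-enyl)phenyl]-2,3-dihydro-4H-pyran-4-one | CC(C)=CCc1cc([C@H]2CC(=O)C=CO2)cc(CC=C(C)C)c1O[Si](C)(C)C(C)(C)C | intermediate
8 | methyl acetoacetate | COC(=O)CC(C)=O | starting material
9 | methyl 2-acetyl-5-methylhex-4-enoate (racemic) | COC(=O)C(CC=C(C)C)C(C)=O | intermediate
10 | methyl 2-(3-methylbut-2-enyl)-3-(trimethylsilyloxy)but-2-enoate (E/Z mixture) | COC(=O)C(CC=C(C)C)=C(C)O[Si](C)(C)C | intermediate
11 | 1-methoxy-2-(3-methylbut-2-enyl)-1,3-bis(trimethylsilyloxy)buta-1,3-diene | COC(O[Si](C)(C)C)=C(CC=C(C)C)C(=C)O[Si](C)(C)C | intermediate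
12 | methyl 4-[(2S,6R)-6-Ar-4-(trimethylsilyloxy)-5,6-dihydro-2H-pyran-2-yl]-2-(3-methylbut-2-enyl)-3-(trimethylsilyloxy)but-2-enoate, Ar as defined above | COC(=O)C(CC=C(C)C)=C(C[C@H]1C=C(O[Si](C)(C)C)C[C@H](c2cc(CC=C(C)C)c(O[Si](C)(C)C(C)(C)C)c(CC=C(C)C)c2)O1)O[Si](C)(C)C | intermediate
13 | methyl 4-[(2R)-2-Ar-4-oxo-3,4-dihydro-2H-pyran-6-yl]-2-(3-methylbut-2-enyl)-3-(trimethylsilyloxy)but-2-enoate | COC(=O)C(CC=C(C)C)=C(CC1=CC(=O)C[C@H](c2cc(CC=C(C)C)c(O[Si](C)(C)C(C)(C)C)c(CC=C(C)C)c2)O1)O[Si](C)(C)C | intermediate
14 | methyl 2-{[(2R)-2-Ar-4-oxo-3,4-dihydro-2H-pyran-6-yl]acetyl}-5-methylhex-4-enoate (epimers at the ester α-carbon) | COC(=O)C(CC=C(C)C)C(=O)CC1=CC(=O)C[C@H](c2cc(CC=C(C)C)c(O[Si](C)(C)C(C)(C)C)c(CC=C(C)C)c2)O1 | intermediate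
15 | (2R)-2-[4-(tert-butyldimethylsilyloxy)-3,5-bis(3-methylbut-2-enyl)phenyl]-5,7-dihydroxy-6-(3-methylbut-2-enyl)chroman-4-one | CC(C)=CCc1cc([C@H]2CC(=O)c3c(cc(O)c(CC=C(C)C)c3O)O2)cc(CC=C(C)C)c1O[Si](C)(C)C(C)(C)C | intermediate
16 | (2R)-5,7-dihydroxy-2-[4-hydroxy-3,5-bis(3-methylbut-2-enyl)phenyl]-6-(3-methylbut-2-enyl)chroman-4-one | CC(C)=CCc1cc([C@H]2CC(=O)c3c(cc(O)c(CC=C(C)C)c3O)O2)cc(CC=C(C)C)c1O | target

**Step count and risks**

Total steps: 10. Longest linear sequence: 7 steps (steps 1, 2, 3, 7, 8, 9, 10; the diene branch through steps 4, 5, 6 is equally long).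

Steps most likely to fail:

1. Step 3. The electron-rich aldehyde may react slowly at the catalyst, so that an unselective background addition erodes the facial selectivity, and the acid used for ring closure may add to the prenyl alkenes. Fallback, setting out from 4 and returning at 7: the C2–C3 bond would be made by a reagent-controlled boron aldol reaction. (E)-4-Chlorobut-3-en-2-one is enolized with Ipc2BCl and Et3N, using the pinene-derived enantiomer that delivers the (R)-carbinol, and added to 4 at −78 °C. This should give (1E,5R)-5-[4-(tert-butyldimethylsilyloxy)-3,5-bis(3-methylbut-2-enyl)phenyl]-1-chloro-5-hydroxypent-1-en-3-one F1. Treatment with iPr2NEt and catalytic TMSOTf should then close ring C by 6-endo oxa-conjugate addition and loss of chloride to give 7, with no CF3CO2H involved.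

2. Step 8. The acetic acid released may protodesilylate the ring silyl enol ether to the saturated ketone before oxidation, and divalent palladium may be diverted by the alkenes or the β-dicarbonyl unit. Fallback, setting out from 12 and returning at 14: the oxidation would be done by selenoxide elimination. PhSeCl (1.0 equiv, CH2Cl2, −78 °C) reacts fastest with the ring silyl enol ether and, after aqueous work-up, should give the α-selanyl ketone methyl 2-{[(2S,6R)-6-Ar-4-oxo-3-(phenylselanyl)tetrahydropyran-2-yl]acetyl}-5-methylhex-4-enoate F2. H2O2 with pyridine in CH2Cl2 at 0 °C would convert it into the selenoxide methyl 2-{[(2S,6R)-6-Ar-4-oxo-3-(phenylseleninyl)tetrahydropyran-2-yl]acetyl}-5-methylhex-4-enoate F3. Its syn-elimination can only take the C8a hydrogen and should give 14.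

3. Step 9. Ring closure may be slow because the ester sits next to an enolized β-keto ester, and long exposure to base could then allow C3 enolization, opening of ring C and loss of optical purity. Fallback, setting out from 14 and returning at 15: the acylation would be run without base through a ketene. Heating 14 in xylene at 140 °C with removal of methanol should extrude methanol to give the acylketene (2R)-2-Ar-6-[3-(oxomethylidene)-6-methyl-2-oxohept-5-enyl]-2,3-dihydro-4H-pyran-4-one F4. Its ketene carbon C5 is held within reach of the enol-ether carbon C4a and should acylate it; tautomerization then gives 15.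

**Further compounds**

F1 | step 3 | (1E,5R)-5-[4-(tert-butyldimethylsilyloxy)-3,5-bis(3-methylbut-2-enyl)phenyl]-1-chloro-5-hydroxypent-1-en-3-one | Cl/C=C/C(=O)C[C@@H](O)c1cc(CC=C(C)C)c(O[Si](C)(C)C(C)(C)C)c(CC=C(C)C)c1
F2 | step 8 | methyl 2-{[(2S,6R)-6-Ar-4-oxo-3-(phenylselanyl)tetrahydropyran-2-yl]acetyl}-5-methylhex-4-enoate | COC(=O)C(CC=C(C)C)C(=O)C[C@@H]1O[C@@H](c2cc(CC=C(C)C)c(O[Si](C)(C)C(C)(C)C)c(CC=C(C)C)c2)CC(=O)C1[Se]c3ccccc3
F3 | step 8 | methyl 2-{[(2S,6R)-6-Ar-4-oxo-3-(phenylseleninyl)tetrahydropyran-2-yl]acetyl}-5-methylhex-4-enoate | COC(=O)C(CC=C(C)C)C(=O)C[C@@H]1O[C@@H](c2cc(CC=C(C)C)c(O[Si](C)(C)C(C)(C)C)c(CC=C(C)C)c2)CC(=O)C1[Se](=O)c3ccccc3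
F4 | step 9 | (2R)-2-Ar-6-[3-(oxomethylidene)-6-methyl-2-oxohept-5-enyl]-2,3-dihydro-4H-pyran-4-one (acylketene) | O=C=C(CC=C(C)C)C(=O)CC1=CC(=O)C[C@H](c2cc(CC=C(C)C)c(O[Si](C)(C)C(C)(C)C)c(CC=C(C)C)c2)O1
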